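**Retrosynthetic overview**

1. Stenophyllol B (33) comes from its octamethyl ether 32. The dihydrofuran O–C2 bond of 32 is made by cationic closure of the ring D phenol after the vinyl group of 27 is cut to a one-carbon handle that receives the last 4-methoxyphenyl group.
2. The strategy rests on one feature. Furan C3 is bonded to the ring D carbon that lies between the furan-oxygen carbon and the carbon holding indane C2, and it is the only sp3 atom linking rings C and D in the eight-membered carbocycle. The ring D oxygen can therefore deliver it by a [3,3] shift that contracts the twelve-membered aryl cinnamyl ether 25 to 27.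
3. Macrocycle 25 comes from ring-closing metathesis of styrene/allyl ether 24. Ring C and the diarylmethine come from a Friedel–Crafts reaction of carbinol 19 with 1-bromo-3,5-dimethoxybenzene.
4. The all-trans indane aldehyde 18 comes from cationic cyclisation of lactone 14. Its C2 configuration is set by an Ireland–Claisen rearrangement with chirality transfer from the (S)-allylic alcohol 4.
5. Ring order: five-membered indane ring, then the twelve-membered ether, then the eight-membered carbocycle, then the dihydrofuran.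

Key step: step 16

Remark on labels: ring A is the benzo ring of the indane, ring C the dimethoxyphenyl ring between the diarylmethine and furan C3, ring D the benzofuran benzene ring. Indane C1 carries a 4-methoxyphenyl group, C2 carries ring D, C3 carries the diarylmethine.

Assumption: 3-hydroxy-5-methoxybenzaldehyde (1) and a THF solution of 4-methoxyphenylmagnesium bromide (12) are bought, and minor diastereomers from steps 5 and 12 are taken to be separable by chromatography.

**Route**

Step 1
Reactants: 1 3-hydroxy-5-methoxybenzaldehyde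
Product: 2 3-methoxy-5-(triisopropylsilyloxy)benzaldehyde
Conditions: TIPSCl, imidazole, DMF, rt
Reagents that add atoms: triisopropylsilyl chloride CC(C)[Si](Cl)(C(C)C)C(C)C
Why: Standard phenol silylation; the bulky aryl silyl ether should survive the bases, hydrides, Grignard reagents and protic acid used before step 14.

Step 2
Reactants: 2 3-methoxy-5-(triisopropylsilyloxy)benzaldehyde
Product: 3 (E)-4-[3-methoxy-5-(triisopropylsilyloxy)phenyl]but-3-en-2-one
Conditions: Ph3P=CHC(O)CH3, toluene, 100 °C
Reagents that add atoms: 1-(triphenylphosphoranylidene)propan-2-one CC(=O)C=P(c1ccccc1)(c1ccccc1)c1ccccc1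
Why: Wittig olefination with a stabilised ylide should give the E-enone.

Step 3
Reactants: 3 (E)-4-[3-methoxy-5-(triisopropylsilyloxy)phenyl]but-3-en-2-one
Product: 4 (S,E)-4-[3-methoxy-5-(triisopropylsilyloxy)phenyl]but-3-en-2-ol
Conditions: (R)-2-methyl-CBS-oxazaborolidine (15 mol%), catecholborane, toluene, −78 °C
Reagents that add atoms: none
Why: Corey–Bakshi–Shibata reduction; the alkenyl group acts as the large substituent, so the (R)-catalyst should deliver hydride 1,2 to give the (S)-carbinol.

Step 4
Reactants: 4 (S,E)-4-[3-methoxy-5-(triisopropylsilyloxy)phenyl]but-3-en-2-ol; 5 3,5-dimethoxyphenylacetic acid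
Product: 6 (S,E)-4-[3-methoxy-5-(triisopropylsilyloxy)phenyl]but-3-en-2-yl 2-(3,5-dimethoxyphenyl)acetate
Conditions: DCC, DMAP (cat.), CH2Cl2, 0 °C to rt
Reagents that add atoms: none
Why: Steglich esterification joins the ring A and ring D fragments without touching the carbinol stereocentre.

Step 5
Reactants: 6 (S,E)-4-[3-methoxy-5-(triisopropylsilyloxy)phenyl]but-3-en-2-yl 2-(3,5-dimethoxyphenyl)acetate
Product: 9 (2R,3R,E)-2-(3,5-dimethoxyphenyl)-3-[3-methoxy-5-(triisopropylsilyloxy)phenyl]hex-4-enoic acid, via silyl ketene acetal 7 (not isolated), via trimethylsilyl ester 8 (not isolated)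
Conditions: LiN(SiMe3)2, Me3SiCl, THF, −78 °C to 40 °C; then 1 M HCl
Reagents that add atoms: none
Why: Ireland–Claisen rearrangement through a chair with the carbinol methyl pseudo-equatorial should transfer the (S)-carbinol chirality to C3 (the future indane C2) and give the E-propenyl group, while the aryl-cis-to-oxygen enolate should give the 2,3-syn acid; C2 is equilibrated in step 10, so only the chirality transfer has to be clean.

Step 6
Reactants: 9 (2R,3R,E)-2-(3,5-dimethoxyphenyl)-3-[3-methoxy-5-(triisopropylsilyloxy)phenyl]hex-4-enoic acid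
Product: 11 (2R,3R)-2-(3,5-dimethoxyphenyl)-3-[3-methoxy-5-(triisopropylsilyloxy)phenyl]-4-oxobutanoic acid, via diol 10 (not isolated)
Conditions: OsO4 (2 mol%), NaIO4, 2,6-lutidine, dioxane–H2O, rt
Reagents that add atoms: osmium tetroxide O=[Os](=O)(=O)=O (catalytic oxygen carrier); sodium periodate [Na+].[O-]I(=O)(=O)=O (terminal oxidant)
Why: Lemieux–Johnson cleavage removes the propenyl terminus without ozone near the electron-rich arenes, and ring–chain tautomerism of the oxo acid to its hydroxylactone should shield the α-aryl aldehyde from enolisation.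

Step 7
Reactants: 11 (2R,3R)-2-(3,5-dimethoxyphenyl)-3-[3-methoxy-5-(triisopropylsilyloxy)phenyl]-4-oxobutanoic acid; 12 4-methoxyphenylmagnesium bromide
Product: 14 3,4-trans-3-(3,5-dimethoxyphenyl)-5-(4-methoxyphenyl)-4-[3-methoxy-5-(triisopropylsilyloxy)phenyl]dihydrofuran-2(3H)-one (C5 epimers), via hydroxy acid 13 (not isolated)
Conditions: 12 (3.5 equiv), CeCl3, THF, −78 °C to 0 °C; then 1 M HCl, rt
Reagents that add atoms: none
Why: Addition of a weakly basic organocerium reagent to the formyl carboxylate (as in arylation of formyl acids to lactones) followed by acid lactonisation; the carbinol configuration is irrelevant because this centre is ionised in step 8.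

Step 8
Reactants: 14 3,4-trans-3-(3,5-dimethoxyphenyl)-5-(4-methoxyphenyl)-4-[3-methoxy-5-(triisopropylsilyloxy)phenyl]dihydrofuran-2(3H)-one
Product: 15 1,2-trans-2,3-cis-5,7-dimethoxy-1-(4-methoxyphenyl)-2-[3-methoxy-5-(triisopropylsilyloxy)phenyl]indane-3-carboxylic acid
Conditions: TFA, CH2Cl2, −10 °C to rt
Reagents that add atoms: none
Why: Friedel–Crafts cyclialkylation: acid ionises the 4-methoxybenzylic lactone C–O bond and ring A attacks through the carbon ortho to the chain and ortho/para to its methoxy groups, the C1 aryl settling trans to the C2 aryl; the run is kept cold and stopped at full conversion so that reversible proton loss next to the cation cannot erode C2.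

Step 9
Reactants: 15 1,2-trans-2,3-cis-5,7-dimethoxy-1-(4-methoxyphenyl)-2-[3-methoxy-5-(triisopropylsilyloxy)phenyl]indane-3-carboxylic acid
Product: 16 1,2-trans-2,3-cis-[5,7-dimethoxy-1-(4-methoxyphenyl)-2-[3-methoxy-5-(triisopropylsilyloxy)phenyl]indan-3-yl]methanol
Conditions: BH3·SMe2, THF, 0 °C to rt
Reagents that add atoms: none
Why: Borane reduces the carboxylic acid chemoselectively and leaves the aryl silyl ether alone.

Step 10
Reactants: 16 1,2-trans-2,3-cis-[5,7-dimethoxy-1-(4-methoxyphenyl)-2-[3-methoxy-5-(triisopropylsilyloxy)phenyl]indan-3-yl]methanol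
Product: 18 all-trans-5,7-dimethoxy-1-(4-methoxyphenyl)-2-[3-methoxy-5-(triisopropylsilyloxy)phenyl]indane-3-carbaldehyde, via cis aldehyde 17 (not isolated)
Conditions: Dess–Martin periodinane, NaHCO3, CH2Cl2, 0 °C; then DBU (0.5 equiv), rt
Reagents that add atoms: none
Why: Dess–Martin oxidation followed by base equilibration through the enol of the α-aryl aldehyde should move C3 to the more stable 2,3-trans arrangement, while C1 and C2 carry no acidic hydrogen.

Step 11
Reactants: 18 all-trans-5,7-dimethoxy-1-(4-methoxyphenyl)-2-[3-methoxy-5-(triisopropylsilyloxy)phenyl]indane-3-carbaldehyde; 12 4-methoxyphenylmagnesium bromide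
Product: 19 all-trans-[5,7-dimethoxy-1-(4-methoxyphenyl)-2-[3-methoxy-5-(triisopropylsilyloxy)phenyl]indan-3-yl](4-methoxyphenyl)methanol (carbinol epimers)
Conditions: 12 (1.5 equiv), THF, −78 °C to 0 °C; aq NH4Cl
Reagents that add atoms: none
Why: Grignard addition to the aldehyde; the carbinol centre need not be controlled because it is ionised in step 12.

Step 12
Reactants: 19 all-trans-[5,7-dimethoxy-1-(4-methoxyphenyl)-2-[3-methoxy-5-(triisopropylsilyloxy)phenyl]indan-3-yl](4-methoxyphenyl)methanol; 20 1-bromo-3,5-dimethoxybenzene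
Product: 21 (1S,2S,3R)-3-[(R)-(2-bromo-4,6-dimethoxyphenyl)(4-methoxyphenyl)methyl]-5,7-dimethoxy-1-(4-methoxyphenyl)-2-[3-methoxy-5-(triisopropylsilyloxy)phenyl]indane
Conditions: 20 (10 equiv), TFA, CH2Cl2, −20 °C to 0 °C
Reagents that add atoms: none
Why: Friedel–Crafts benzylation in which 20 attacks the 4-methoxybenzylic cation through C2 (para to one methoxy group, the site at which 20 is formylated); the methine is set by substrate control, since in the cation conformer with indane C3–H eclipsing the aryl-bearing bond the arene should approach past C2–H and away from the peri hydrogen of ring A, and the 2,3-trans indane keeps ring D from closing a five-membered ring onto the cation.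

Step 13
Reactants: 21 (1S,2S,3R)-3-[(R)-(2-bromo-4,6-dimethoxyphenyl)(4-methoxyphenyl)methyl]-5,7-dimethoxy-1-(4-methoxyphenyl)-2-[3-methoxy-5-(triisopropylsilyloxy)phenyl]indane
Product: 22 (1S,2S,3R)-3-[(R)-(2,4-dimethoxy-6-vinylphenyl)(4-methoxyphenyl)methyl]-5,7-dimethoxy-1-(4-methoxyphenyl)-2-[3-methoxy-5-(triisopropylsilyloxy)phenyl]indane
Conditions: vinylboronic acid pinacol ester, Pd(OAc)2 (5 mol%), SPhos (10 mol%), K3PO4, toluene–H2O, 90 °C
Reagents that add atoms: vinylboronic acid pinacol ester C=CB1OC(C)(C)C(C)(C)O1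
Why: Suzuki–Miyaura vinylation with a biarylphosphine ligand suited to hindered, electron-rich aryl bromides; it is run before the allyl ether is present so that no allyl aryl ether is exposed to zerovalent palladium.

Step 14
Reactants: 22 (1S,2S,3R)-3-[(R)-(2,4-dimethoxy-6-vinylphenyl)(4-methoxyphenyl)methyl]-5,7-dimethoxy-1-(4-methoxyphenyl)-2-[3-methoxy-5-(triisopropylsilyloxy)phenyl]indane
Product: 24 (1S,2S,3R)-2-(3-allyloxy-5-methoxyphenyl)-3-[(R)-(2,4-dimethoxy-6-vinylphenyl)(4-methoxyphenyl)methyl]-5,7-dimethoxy-1-(4-methoxyphenyl)indane, via caesium phenoxide 23 (not isolated)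
Conditions: CsF, allyl bromide, DMF, rt
Reagents that add atoms: allyl bromide C=CCBr
Why: Fluoride cleaves the aryl silyl ether and the caesium phenoxide is O-allylated in the same flask (Williamson ether synthesis).

Step 15
Reactants: 24 (1S,2S,3R)-2-(3-allyloxy-5-methoxyphenyl)-3-[(R)-(2,4-dimethoxy-6-vinylphenyl)(4-methoxyphenyl)methyl]-5,7-dimethoxy-1-(4-methoxyphenyl)indane
Product: 25 twelve-membered (E)-aryl cinnamyl ether macrocycle on the trans,trans-indane
Conditions: second-generation Grubbs catalyst Ru(=CHPh)Cl2(H2IMes)(PCy3) (10 mol%), 1,4-benzoquinone (cat.), CH2Cl2 (1 mM), 40 °C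
Reagents that add atoms: none
Why: Ring-closing metathesis with loss of ethylene; the carbene should load on the allyl ether and close onto the styrene, and reversible metathesis should favour the conjugated E-alkene.

Step 16
Reactants: 25 twelve-membered (E)-aryl cinnamyl ether macrocycle on the trans,trans-indane
Product: 27 eight-membered carbocycle with vinyl group at furan C3 and free ring D phenol, via dienone 26 (not isolated)
Conditions: PhNEt2 (degassed), 190 °C, sealed tube
Reagents that add atoms: none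
Why: Proposed new method: on heating, the aryl cinnamyl ether should undergo a concerted suprafacial [3,3] shift through a chair-like six-membered transition state in which the O–CH2 bond breaks as the ring C-bearing alkene carbon bonds to the ring D carbon ortho to oxygen, and dienone 26 then tautomerises to phenol 27. The closest known reactions are the thermal aromatic Claisen rearrangement of acyclic aryl cinnamyl ethers and ring-contracting Ireland–Claisen rearrangements of macrolactones; contraction of a macrocyclic aryl ether to an eight-membered carbocycle is not known. The eight-membered ring is closed by transannular ring contraction: the new C–C bond spans the twelve-membered ring and the four atoms O, CH2, CH and the ring D C–O carbon leave it, so no end-to-end medium-ring cyclisation is needed. The new stereocentre (furan C3) is controlled by the E-alkene, which places ring C pseudo-equatorial in the chair, together with the alkene face on which the trans-fused indane and the (R)-methine let ring D approach; the chair drawn for 26 leads to the required (R) centre. The step needs bonding at the ortho carbon between the oxygen-bearing carbon and the indane-bearing carbon, and the tether secures this because the other ortho carbon is para to the anchor and could only rearomatise to a para-bridged benzene with a six-atom bridge. A neutral thermal protocol in an amine solvent is chosen so that the shift stays concerted and the cinnamyl unit does not ionise.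

Step 17
Reactants: 27 eight-membered carbocycle with vinyl group at furan C3 and free ring D phenol
Product: 30 2-hydroxy-2,3-dihydrobenzofuran (lactol) fused to the eight-membered ring, via diol 28 (not isolated), via hydroxy aldehyde 29 (not isolated)
Conditions: OsO4 (5 mol%), NaIO4, 2,6-lutidine, dioxane–H2O, rt
Reagents that add atoms: osmium tetroxide O=[Os](=O)(=O)=O (catalytic oxygen carrier); sodium periodate [Na+].[O-]I(=O)(=O)=O (terminal oxidant)
Why: Lemieux–Johnson cleavage of the vinyl group; the aldehyde should be trapped at once by the neighbouring phenol as the lactol, which protects the doubly benzylic furan C3 from enolisation.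

Step 18
Reactants: 30 2-hydroxy-2,3-dihydrobenzofuran (lactol) fused to the eight-membered ring; 12 4-methoxyphenylmagnesium bromide
Product: 31 ring D phenol bearing the (4-methoxyphenyl)hydroxymethyl group at furan C3 (carbinol epimers)
Conditions: 12 (4 equiv), THF, 0 °C to rt; aq NH4Cl
Reagents that add atoms: none
Why: The first equivalent of Grignard reagent opens the lactol to the phenoxide aldehyde and the second adds to the aldehyde; the carbinol configuration is irrelevant because it is ionised in step 19.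

Step 19
Reactants: 31 ring D phenol bearing the (4-methoxyphenyl)hydroxymethyl group at furan C3
Product: 32 octa-O-methylstenophyllol B
Conditions: TsOH·H2O (20 mol%), CH2Cl2, 0 °C
Reagents that add atoms: none
Why: Acid ionises the 4-methoxybenzylic alcohol to a quinone-methide-like cation that the phenol traps in a five-membered closure; the reversible closure should settle on the trans-2,3-dihydrobenzofuran with the aryl group anti to ring C.

Step 20
Reactants: 32 octa-O-methylstenophyllol B
Product: 33 stenophyllol B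
Conditions: BBr3 (20 equiv), CH2Cl2, −78 °C to rt; then MeOH, H2O
Reagents that add atoms: none
Why: Boron tribromide cleaves all eight aryl methyl ethers by SN2 attack of bromide at methyl, which touches no stereocentre; the cyclic benzylic ether is expected to survive as in related permethylated resveratrol oligomers.

**Compound list**

1 | 3-hydroxy-5-methoxybenzaldehyde | COc1cc(O)cc(C=O)c1 | starting material
2 | 3-methoxy-5-(triisopropylsilyloxy)benzaldehyde | COc1cc(O[Si](C(C)C)(C(C)C)C(C)C)cc(C=O)c1 | intermediate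
3 | (E)-4-[3-methoxy-5-(triisopropylsilyloxy)phenyl]but-3-en-2-one | COc1cc(O[Si](C(C)C)(C(C)C)C(C)C)cc(/C=C/C(C)=O)c1 | intermediate
4 | (S,E)-4-[3-methoxy-5-(triisopropylsilyloxy)phenyl]but-3-en-2-ol | C[C@H](O)/C=C/c1cc(OC)cc(O[Si](C(C)C)(C(C)C)C(C)C)c1 | intermediate
5 | 3,5-dimethoxyphenylacetic acid | COc1cc(CC(O)=O)cc(OC)c1 | starting material
6 | (S,E)-4-[3-methoxy-5-(triisopropylsilyloxy)phenyl]but-3-en-2-yl 2-(3,5-dimethoxyphenyl)acetate | C[C@H](OC(=O)Cc1cc(OC)cc(OC)c1)/C=C/c1cc(OC)cc(O[Si](C(C)C)(C(C)C)C(C)C)c1 | intermediate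
7 | trimethylsilyl ketene acetal of 6 (aryl cis to OSiMe3) | C[C@H](O/C(O[Si](C)(C)C)=C/c1cc(OC)cc(OC)c1)/C=C/c1cc(OC)cc(O[Si](C(C)C)(C(C)C)C(C)C)c1 | intermediate
8 | trimethylsilyl ester of acid 9 | COc1cc(O[Si](C(C)C)(C(C)C)C(C)C)cc(c1)[C@H](/C=C/C)[C@H](c1cc(OC)cc(OC)c1)C(=O)O[Si](C)(C)C | intermediate
9 | (2R,3R,E)-2-(3,5-dimethoxyphenyl)-3-[3-methoxy-5-(triisopropylsilyloxy)phenyl]hex-4-enoic acid (2,3-syn) | COc1cc(O[Si](C(C)C)(C(C)C)C(C)C)cc(c1)[C@H](/C=C/C)[C@H](c1cc(OC)cc(OC)c1)C(O)=O | intermediate
10 | 4,5-dihydroxy derivative of 9 (diol, diastereomer mixture at C4 and C5) | COc1cc(O[Si](C(C)C)(C(C)C)C(C)C)cc(c1)[C@H](C(O)C(C)O)[C@H](c1cc(OC)cc(OC)c1)C(O)=O | intermediate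
11 | (2R,3R)-2-(3,5-dimethoxyphenyl)-3-[3-methoxy-5-(triisopropylsilyloxy)phenyl]-4-oxobutanoic acid (open form of the hydroxylactone tautomer) | COc1cc(O[Si](C(C)C)(C(C)C)C(C)C)cc(c1)[C@H](C=O)[C@H](c1cc(OC)cc(OC)c1)C(O)=O | intermediate
12 | 4-methoxyphenylmagnesium bromide | COc1ccc([Mg]Br)cc1 | starting material
13 | 2-(3,5-dimethoxyphenyl)-4-hydroxy-4-(4-methoxyphenyl)-3-[3-methoxy-5-(triisopropylsilyloxy)phenyl]butanoic acid (C4 epimers) | COc1cc(O[Si](C(C)C)(C(C)C)C(C)C)cc(c1)[C@H](C(O)c1ccc(OC)cc1)[C@H](c1cc(OC)cc(OC)c1)C(O)=O | intermediate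
14 | 3,4-trans-3-(3,5-dimethoxyphenyl)-5-(4-methoxyphenyl)-4-[3-methoxy-5-(triisopropylsilyloxy)phenyl]dihydrofuran-2(3H)-one (C5 epimers) | COc1cc(O[Si](C(C)C)(C(C)C)C(C)C)cc(c1)[C@@H]1C(c2ccc(OC)cc2)OC(=O)[C@H]1c1cc(OC)cc(OC)c1 | intermediate
15 | 1,2-trans-2,3-cis-5,7-dimethoxy-1-(4-methoxyphenyl)-2-[3-methoxy-5-(triisopropylsilyloxy)phenyl]indane-3-carboxylic acid | COc1ccc([C@H]2c3c(OC)cc(OC)cc3[C@H](C(O)=O)[C@@H]2c2cc(OC)cc(O[Si](C(C)C)(C(C)C)C(C)C)c2)cc1 | intermediate
16 | 1,2-trans-2,3-cis-[5,7-dimethoxy-1-(4-methoxyphenyl)-2-[3-methoxy-5-(triisopropylsilyloxy)phenyl]indan-3-yl]methanol | COc1ccc([C@H]2c3c(OC)cc(OC)cc3[C@H](CO)[C@@H]2c2cc(OC)cc(O[Si](C(C)C)(C(C)C)C(C)C)c2)cc1 | intermediate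
17 | 1,2-trans-2,3-cis-5,7-dimethoxy-1-(4-methoxyphenyl)-2-[3-methoxy-5-(triisopropylsilyloxy)phenyl]indane-3-carbaldehyde | COc1ccc([C@H]2c3c(OC)cc(OC)cc3[C@H](C=O)[C@@H]2c2cc(OC)cc(O[Si](C(C)C)(C(C)C)C(C)C)c2)cc1 | intermediate
18 | all-trans-5,7-dimethoxy-1-(4-methoxyphenyl)-2-[3-methoxy-5-(triisopropylsilyloxy)phenyl]indane-3-carbaldehyde | COc1ccc([C@H]2c3c(OC)cc(OC)cc3[C@@H](C=O)[C@@H]2c2cc(OC)cc(O[Si](C(C)C)(C(C)C)C(C)C)c2)cc1 | intermediate
19 | all-trans-[5,7-dimethoxy-1-(4-methoxyphenyl)-2-[3-methoxy-5-(triisopropylsilyloxy)phenyl]indan-3-yl](4-methoxyphenyl)methanol (carbinol epimers) | COc1ccc([C@H]2c3c(OC)cc(OC)cc3[C@@H](C(O)c3ccc(OC)cc3)[C@@H]2c2cc(OC)cc(O[Si](C(C)C)(C(C)C)C(C)C)c2)cc1 | intermediate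
20 | 1-bromo-3,5-dimethoxybenzene | COc1cc(Br)cc(OC)c1 | starting material
21 | (1S,2S,3R)-3-[(R)-(2-bromo-4,6-dimethoxyphenyl)(4-methoxyphenyl)methyl]-5,7-dimethoxy-1-(4-methoxyphenyl)-2-[3-methoxy-5-(triisopropylsilyloxy)phenyl]indane | COc1ccc([C@H]2c3c(OC)cc(OC)cc3[C@@H]([C@H](c3ccc(OC)cc3)c3c(OC)cc(OC)cc3Br)[C@@H]2c2cc(OC)cc(O[Si](C(C)C)(C(C)C)C(C)C)c2)cc1 | intermediate
22 | (1S,2S,3R)-3-[(R)-(2,4-dimethoxy-6-vinylphenyl)(4-methoxyphenyl)methyl]-5,7-dimethoxy-1-(4-methoxyphenyl)-2-[3-methoxy-5-(triisopropylsilyloxy)phenyl]indane | COc1ccc([C@H]2c3c(OC)cc(OC)cc3[C@@H]([C@H](c3ccc(OC)cc3)c3c(OC)cc(OC)cc3C=C)[C@@H]2c2cc(OC)cc(O[Si](C(C)C)(C(C)C)C(C)C)c2)cc1 | intermediate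
23 | caesium phenoxide of desilylated 22 | COc1ccc([C@H]2c3c(OC)cc(OC)cc3[C@@H]([C@H](c3ccc(OC)cc3)c3c(OC)cc(OC)cc3C=C)[C@@H]2c2cc(OC)cc([O-])c2)cc1.[Cs+] | intermediate
24 | (1S,2S,3R)-2-(3-allyloxy-5-methoxyphenyl)-3-[(R)-(2,4-dimethoxy-6-vinylphenyl)(4-methoxyphenyl)methyl]-5,7-dimethoxy-1-(4-methoxyphenyl)indane | COc1ccc([C@H]2c3c(OC)cc(OC)cc3[C@@H]([C@H](c3ccc(OC)cc3)c3c(OC)cc(OC)cc3C=C)[C@@H]2c2cc(OC)cc(OCC=C)c2)cc1 | intermediate
25 | twelve-membered (E)-aryl cinnamyl ether macrocycle on the trans,trans-indane; indane C1 (S), C2 (S), C3 (R), methine (R); ring atoms are indane C2 and C3, the methine, two ring C carbons, CH=CH, CH2, O and three ring D carbons | COc1ccc([C@H]2c3c(OC)cc(OC)cc3[C@H]3[C@H](c4ccc(OC)cc4)c4c(OC)cc(OC)cc4/C=C/COc4cc(OC)cc(c4)[C@H]23)cc1 | intermediate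
26 | ortho-dienone from the [3,3] shift of 25 (ring D as a 6-substituted cyclohexa-2,4-dienone) | COc1ccc([C@H]2c3c(OC)cc(OC)cc3[C@H]3[C@H](c4ccc(OC)cc4)c4c(OC)cc(OC)cc4[C@@H](C=C)[C@@H]4C(=O)C=C(OC)C=C4[C@H]23)cc1 | intermediate
27 | eight-membered carbocycle with (R)-vinyl-bearing furan C3 and free ring D phenol | COc1ccc([C@H]2c3c(OC)cc(OC)cc3[C@H]3[C@H](c4ccc(OC)cc4)c4c(OC)cc(OC)cc4[C@@H](C=C)c4c(O)cc(OC)cc4[C@H]23)cc1 | intermediate
28 | 1,2-diol from dihydroxylation of the vinyl group of 27 (carbinol epimers) | COc1ccc([C@H]2c3c(OC)cc(OC)cc3[C@H]3[C@H](c4ccc(OC)cc4)c4c(OC)cc(OC)cc4[C@@H](C(O)CO)c4c(O)cc(OC)cc4[C@H]23)cc1 | intermediate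
29 | open hydroxy aldehyde (formyl group on furan C3, free phenol) | COc1ccc([C@H]2c3c(OC)cc(OC)cc3[C@H]3[C@H](c4ccc(OC)cc4)c4c(OC)cc(OC)cc4[C@@H](C=O)c4c(O)cc(OC)cc4[C@H]23)cc1 | intermediate
30 | 2-hydroxy-2,3-dihydrobenzofuran (lactol, anomer mixture) fused to the eight-membered ring | COc1ccc([C@H]2c3c(OC)cc(OC)cc3[C@H]3[C@H](c4ccc(OC)cc4)c4c(OC)cc(OC)cc4[C@@H]4c5c(cc(OC)cc5[C@H]23)OC4O)cc1 | intermediate
31 | ring D phenol bearing the (4-methoxyphenyl)hydroxymethyl group at furan C3 (carbinol epimers) | COc1ccc([C@H]2c3c(OC)cc(OC)cc3[C@H]3[C@H](c4ccc(OC)cc4)c4c(OC)cc(OC)cc4[C@@H](C(O)c4ccc(OC)cc4)c4c(O)cc(OC)cc4[C@H]23)cc1 | intermediate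
32 | octa-O-methylstenophyllol B (trans-2,3-dihydrobenzofuran; furan C2 (R), C3 (R)) | COc1ccc([C@H]2c3c(OC)cc(OC)cc3[C@H]3[C@H](c4ccc(OC)cc4)c4c(OC)cc(OC)cc4[C@@H]4c5c(cc(OC)cc5[C@H]23)O[C@H]4c2ccc(OC)cc2)cc1 | intermediate
33 | stenophyllol B | Oc1ccc([C@H]2c3c(O)cc(O)cc3[C@H]3[C@H](c4ccc(O)cc4)c4c(O)cc(O)cc4[C@@H]4c5c(cc(O)cc5[C@H]23)O[C@H]4c2ccc(O)cc2)cc1 | target

**Step count and risks**

Total step count: 20. Longest linear sequence: 20 steps (1 to 33); compounds 5, 12 and 20 enter as purchased partners.

Steps most likely to fail: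

1. Step 16 (ring-contracting aromatic Claisen rearrangement). The shift may stall because the macrocycle cannot fold into the chair, may ionise to a cinnamyl cation and lose stereochemical fidelity, or may take place on the wrong alkene face and give the epimer at furan C3. The fallback sets out from bromide 21 and comes back at phenol 27, and forms the same ring D–C3 bond by polar chemistry. Bromine–lithium exchange (n-BuLi, THF, −78 °C) and DMF would give the ring C aldehyde F1. Bu4NF then frees the ring D phenol to give phenol aldehyde F2. Its bromomagnesium phenoxide (EtMgBr, toluene–CH2Cl2, high dilution) should add through its ortho carbon to the chelated aldehyde, an ortho-specific hydroxyalkylation in which only the ortho carbon next to the indane-bearing carbon can reach, and this closes the eight-membered ring as the cyclic ortho-hydroxybenzhydrol F3. Excess vinylmagnesium bromide would convert F3 into the ortho-quinone methide F4 and add to it in 1,4 fashion to give 27. Furan C3 is then set by conjugate addition to the cyclic quinone methide and would have to be confirmed by NOE.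

2. Step 12 (intermolecular Friedel–Crafts reaction). Facial selectivity at the methine may be poor or opposite to the model, the arene may react at C4 between its methoxy groups, and proton loss from the cation may give the exocyclic alkene. The fallback sets out from aldehyde 18 and comes back at bromide 21, and brings in the two aryl groups in the reverse order. Iodination of 20 (N-iodosuccinimide, MeCN) gives 1-bromo-2-iodo-3,5-dimethoxybenzene F5, purified at this simple stage. Iodine–magnesium exchange (i-PrMgCl·LiCl, THF, −40 °C) and addition to 18 give the ring C carbinol F6 with unambiguous regiochemistry. Ionisation with TFA in anisole then installs the 4-methoxyphenyl group para-selectively. If the cation face preference is unchanged, the order reversal delivers the methine epimer that step 12 did not.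

3. Step 15 (ring-closing metathesis). Slow closure of the cyclophane may lead to oligomerisation, the alkene may form as an E/Z mixture, and the allyl ether may isomerise. The fallback sets out from bromide 21 and comes back at macrocycle 25, and closes the ring at the C–O bond with the alkene geometry fixed beforehand. Suzuki–Miyaura coupling of 21 with (E)-3-(tert-butyldimethylsilyloxy)prop-1-enylboronic acid pinacol ester (Pd(OAc)2, SPhos, K3PO4) gives the E-cinnamyl silyl ether F7. Bu4NF removes both silyl groups to give the phenol allylic alcohol F8. A Mitsunobu macro-etherification (PPh3, diisopropyl azodicarboxylate, toluene, 1 mM) then gives 25.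

**Further compounds**

F1 | step 16 | ring C aldehyde from 21 (bromine replaced by formyl, silyl ether kept) | COc1ccc([C@H]2c3c(OC)cc(OC)cc3[C@@H]([C@H](c3ccc(OC)cc3)c3c(OC)cc(OC)cc3C=O)[C@@H]2c2cc(OC)cc(O[Si](C(C)C)(C(C)C)C(C)C)c2)cc1
F2 | step 16 | phenol aldehyde (F1 without the silyl group) | COc1ccc([C@H]2c3c(OC)cc(OC)cc3[C@@H]([C@H](c3ccc(OC)cc3)c3c(OC)cc(OC)cc3C=O)[C@@H]2c2cc(OC)cc(O)c2)cc1
F3 | step 16 | cyclic ortho-hydroxybenzhydrol (eight-membered ring closed, hydroxyl on furan C3, epimers) | COc1ccc([C@H]2c3c(OC)cc(OC)cc3[C@H]3[C@H](c4ccc(OC)cc4)c4c(OC)cc(OC)cc4C(O)c4c(O)cc(OC)cc4[C@H]23)cc1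
F4 | step 16 | cyclic ortho-quinone methide (exocyclic C=C between furan C3 and ring D) | COc1ccc([C@H]2c3c(OC)cc(OC)cc3[C@H]3[C@H](c4ccc(OC)cc4)c4c(OC)cc(OC)cc4/C=C4/C(=O)C=C(OC)C=C4[C@H]23)cc1
F5 | step 12 | 1-bromo-2-iodo-3,5-dimethoxybenzene | COc1cc(OC)c(I)c(Br)c1
F6 | step 12 | all-trans-(2-bromo-4,6-dimethoxyphenyl)[5,7-dimethoxy-1-(4-methoxyphenyl)-2-[3-methoxy-5-(triisopropylsilyloxy)phenyl]indan-3-yl]methanol (carbinol epimers) | COc1ccc([C@H]2c3c(OC)cc(OC)cc3[C@@H](C(O)c3c(OC)cc(OC)cc3Br)[C@@H]2c2cc(OC)cc(O[Si](C(C)C)(C(C)C)C(C)C)c2)cc1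
F7 | step 15 | (E)-cinnamyl tert-butyldimethylsilyl ether from 21 (ring D silyl ether kept) | COc1ccc([C@H]2c3c(OC)cc(OC)cc3[C@@H]([C@H](c3ccc(OC)cc3)c3c(OC)cc(OC)cc3/C=C/CO[Si](C)(C)C(C)(C)C)[C@@H]2c2cc(OC)cc(O[Si](C(C)C)(C(C)C)C(C)C)c2)cc1
F8 | step 15 | phenol (E)-cinnamyl alcohol (seco form of 25) | COc1ccc([C@H]2c3c(OC)cc(OC)cc3[C@@H]([C@H](c3ccc(OC)cc3)c3c(OC)cc(OC)cc3/C=C/CO)[C@@H]2c2cc(OC)cc(O)c2)cc1
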